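The vessel held substrate and first nucleophile, stirred over solid second nucleophile, and the charging of dawn, dusk and summer was to be compared.

| flask | substrate | first nucleophile | solid second nucleophile | remark | time |
|---|---|---|---|---|---|
| Tuesday's | 0.079 M | 0.083 M | 0.0711 M | run made earlier |  |
| Friday's | 0.053 M | 0.083 M | 0.0711 M | run made earlier |  |
| Saturday's | 0.12 M | 0.083 M | 0.0711 M | run made earlier |  |
| Wednesday's | 0.079 M | 0.042 M | 0.0711 M | run made earlier |  |
| dawn | 0.079 M (fed, over 6.0 h) | 0.0830 M | 0.0711 M | all else is in the flask from the start; the feed brings no volume worth counting | 15 h |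
| dusk | 0.079 M | 0.0830 M (fed, over 6.0 h) | 0.0711 M | all else is in the flask from the start; the feed brings no volume worth counting | 15 h |
| summer | 0.079 M | 0.0830 M | 0.0711 M | everything together at the start | 15 h |

| run | time / h | target / % |
|---|---|---|
| Tuesday's | 0.667 | 3.2 |
| Tuesday's | 1.00 | 4.0 |
| Tuesday's | 1.50 | 6.9 |
| Tuesday's | 2.50 | 11.5 |
| Tuesday's | 4.00 | 16.8 |
| Tuesday's | 6.00 | 23.5 |
| Tuesday's | 10.0 | 34.0 |
| Friday's | 1.33 | 6.1 |
| Friday's | 2.50 | 11.1 |
| Friday's | 4.00 | 16.1 |
| Friday's | 5.00 | 19.1 |
| Friday's | 6.00 | 22.7 |
| Friday's | 8.00 | 28.8 |
| Friday's | 10.0 | 34.2 |
| Saturday's | 0.500 | 3.2 |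
| Saturday's | 1.33 | 6.0 |
| Saturday's | 2.50 | 11.5 |
| Saturday's | 4.00 | 16.4 |
| Saturday's | 5.00 | 20.7 |
| Saturday's | 8.00 | 28.9 |
| Saturday's | 10.0 | 33.7 |
| Wednesday's | 0.833 | 4.5 |
| Wednesday's | 2.50 | 10.0 |
| Wednesday's | 4.00 | 15.2 |
| Wednesday's | 6.00 | 19.9 |
| Wednesday's | 10.0 | 29.1 |

(readings scatter by 0.5 percentage points)

1. the best flask by amount of target, in percent of the substrate charged; "all alike" if 1.5 percentage points covers them all (dawn / dusk / summer / all alike)
2. amount of target at the end, in percent of the substrate charged, dawn
3. amount of target at the end, in percent of the substrate charged, dusk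
4. amount of target at the end, in percent of the substrate charged, summer

- at the start none of the solid second nucleophile is in solution
- a reading or a percentage of target counts all its forms, free or not

At 10.0 h, Friday's, Tuesday's and Saturday's runs stood at 34.2%, 34.0% and 33.7% of their charges, so I took the loss of substrate as first order. Wednesday's run, with 0.506 of Tuesday's first nucleophile, kept 0.856 of Tuesday's target. I read this as competition: I supposed that first nucleophile and dissolved second nucleophile share what leaves the substrate, target taking the share b/(b+x). Here b is first nucleophile as a fraction of Tuesday's charge, which I assumed constant in this reckoning, and x is the rival fraction. Dividing one capture rate by the other removes time, and the ratio of the two runs gave x = 0.208. Tuesday's share was then 82.8%, which gave a first-order constant of 0.0529 /h and 45.3% for summer. For dawn I counted each portion of substrate from its arrival, which gave 38.7%. For dusk, substrate lost during the feed took the mean share 63.4% of a linearly rising first nucleophile, and later losses took the full share, which gave 40.1%.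

The weak link was x, which rested on one pair of readings with scatter 0.5 percentage points. I pooled the shared times of Wednesday's and Tuesday's runs, and the ratio became 0.865. The rival fraction, read from these runs, became 0.191; it is the first-nucleophile fraction at which both captures run equal. Refitting the constant to 0.0519 /h left summer at 45.4%.

The forecast, lower than my summer figure, gave 42.5% for summer, 40.5% for dusk and 37% for dawn, adding “Summer should be best, though the mechanism stays uncertain”.

The flasks gave 44.5% in summer, 41.9% in dusk and 37.4% in dawn, so summer led.

    substrate ⇌ intermediate (K = 0.0434, k = 0.0503 /h)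
    first nucleophile + intermediate → target (k = 647 /M/h)
    second nucleophile + intermediate → other capture product (k = 454 /M/h)
    first nucleophile + target ⇌ idle adduct, settled at all times (K = 6.60 /M)
    solid second nucleophile ⇌ second nucleophile, rate k5*(cs5 - [second nucleophile]) while solid is left; crystals form when [second nucleophile] > cs5 (solubility = 21.0 mM, k = 0.248 /h)
    second nucleophile → decomposition product (k = 3.29 × 10⁻⁴ /h)

In dawn at 15.0 h, intermediate went to target 3.6 times as fast as to other capture product, a selectivity factor for which first nucleophile at 56.0% of its charge, divided by the rival fraction read from the runs, gives 2.94. Dawn read on to 25 h added 16 points of target, idle adduct counted, against 5.4 points of other capture product, a ratio of 2.95, where the mean of first nucleophile's fractions at those two times, over the rival fraction, gives 2.52.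

The earlier runs and the new flask are simulated with constants of no real substance.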